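## Retrosynthetic overview

1. Endgame on the bicycle: free the C10 alcohol, acetylate C2-OH, reduce the C2 ketone. Numbering used: C1 quaternary C-Me, C2 CH-OAc, C3 CH2, C4 C(OH)iPr, C5 ring-fusion CH, C6 CH-O-veratroyl, C7 CH2, C8/C9 oxirane (C8 methylated), C10 CH-OH.
2. Seven-membered ring: C1–C10 bond by intramolecular aldol addition of the cyclopentanone C1 enolate to an α,β-epoxy aldehyde.
3. Cyclopentane with side chain: isopropyl addition to the C4 ketone; before that a three-component coupling (methyl conjugate addition to a 4-silyloxycyclopentenone, aldol with a β,γ-epoxy aldehyde forming C5–C6, veratroylation in the same flask).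
4. Fragments: epoxy aldehyde from but-3-yn-1-ol (carboalumination, Sharpless epoxidation); enone from cyclopentadiene (enzymatic desymmetrisation); acid chloride from veratric acid.
5. Ring order: oxirane (in the chain fragment), cyclopentane (from the enone), cycloheptane last.

Assumption: the SMILES is read literally. Its (8R,9R) oxirane has C7 and C10 trans, i.e. a strained trans-fused epoxide on the seven-membered ring, so the oxirane is made from an (E)-alkene and the ring is closed around it.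

## Route

Step 1
Reactants: 1 but-3-yn-1-ol
Product: 2 1-[(but-3-yn-1-yloxy)methyl]-4-methoxybenzene
Conditions: NaH, 4-methoxybenzyl chloride, Bu4NI (cat.), THF/DMF, 0 °C to rt
Reagents that add atoms: 4-methoxybenzyl chloride, COc1ccc(CCl)cc1
Why: Williamson ether synthesis masks the future C6 oxygen as a PMB ether that can later be removed oxidatively beside an oxirane and a silyl ether.

Step 2
Reactants: 2 1-[(but-3-yn-1-yloxy)methyl]-4-methoxybenzene
Product: 5 (E)-5-[(4-methoxybenzyl)oxy]-3-methylpent-2-en-1-ol, via alkenylalane 3 (not isolated), via lithium alanate 4 (not isolated)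
Conditions: AlMe3, Cp2ZrCl2 (0.2 equiv), CH2Cl2, 0 °C to rt; then n-BuLi, THF, −78 °C; then (CH2O)n, −78 °C to rt; aq. HCl work-up
Reagents that add atoms: trimethylaluminium, C[Al](C)C; formaldehyde (as paraformaldehyde), C=O
Why: Negishi zirconium-catalysed carboalumination adds methyl and aluminium syn across the alkyne, and hydroxymethylation of the alanate with retention gives the (E)-trisubstituted allylic alcohol (C7 and C10 trans).

Step 3
Reactants: 5 (E)-5-[(4-methoxybenzyl)oxy]-3-methylpent-2-en-1-ol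
Product: 6 [(2R,3R)-3-{2-[(4-methoxybenzyl)oxy]ethyl}-3-methyloxiran-2-yl]methanol
Conditions: Ti(OiPr)4 (0.1 equiv), D-(−)-diethyl tartrate (0.12 equiv), t-BuOOH, 4 Å MS, CH2Cl2, −20 °C
Reagents that add atoms: tert-butyl hydroperoxide, CC(C)(C)OO
Why: Sharpless asymmetric epoxidation with the D-(−)-tartrate delivers oxygen to the face that gives the (2R,3R) oxirane (as for geraniol), and syn addition to the E alkene fixes C8 and C9 of the target with C7 and C10 trans.

Step 4
Reactants: 6 [(2R,3R)-3-{2-[(4-methoxybenzyl)oxy]ethyl}-3-methyloxiran-2-yl]methanol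
Product: 7 tert-butyl{[(2R,3R)-3-{2-[(4-methoxybenzyl)oxy]ethyl}-3-methyloxiran-2-yl]methoxy}dimethylsilane
Conditions: TBSCl, imidazole, DMF, 0 °C to rt
Reagents that add atoms: tert-butyldimethylsilyl chloride, CC(C)(C)[Si](C)(C)Cl
Why: Silyl ether formation protects the future C10 oxygen and blocks Payne rearrangement of the epoxy alcohol.

Step 5
Reactants: 7 tert-butyl{[(2R,3R)-3-{2-[(4-methoxybenzyl)oxy]ethyl}-3-methyloxiran-2-yl]methoxy}dimethylsilane
Product: 8 2-[(2R,3R)-3-({[tert-butyl(dimethyl)silyl]oxy}methyl)-2-methyloxiran-2-yl]ethan-1-ol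
Conditions: DDQ, CH2Cl2/pH 7 phosphate buffer (10:1), 0 °C
Reagents that add atoms: none
Why: Oxidative PMB cleavage by DDQ under buffered conditions leaves the oxirane and the TBS ether intact.

Step 6
Reactants: 8 2-[(2R,3R)-3-({[tert-butyl(dimethyl)silyl]oxy}methyl)-2-methyloxiran-2-yl]ethan-1-ol
Product: 9 2-[(2R,3R)-3-({[tert-butyl(dimethyl)silyl]oxy}methyl)-2-methyloxiran-2-yl]acetaldehyde
Conditions: Dess–Martin periodinane, pyridine, CH2Cl2, 0 °C; crude aldehyde used at once
Reagents that add atoms: none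
Why: Dess–Martin oxidation is non-basic, so the β,γ-epoxy aldehyde forms without β-elimination of the oxirane.

Step 7
Reactants: 10 cyclopenta-1,3-diene (freshly distilled from commercial dicyclopentadiene)
Product: 12 cis-cyclopent-2-ene-1,4-diol (meso), via endoperoxide 11 (not isolated)
Conditions: O2, rose bengal, hν, thiourea, MeOH, −30 °C to rt
Reagents that add atoms: dioxygen, O=O
Why: [4+2] cycloaddition of singlet oxygen followed by thiourea reduction of the O–O bond puts both oxygens on one face, so only the cis (meso) diol forms.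

Step 8
Reactants: 12 cis-cyclopent-2-ene-1,4-diol
Product: 13 cis-cyclopent-4-ene-1,3-diyl diacetate (meso)
Conditions: Ac2O, pyridine, DMAP (cat.), CH2Cl2, 0 °C to rt
Reagents that add atoms: acetic anhydride, CC(=O)OC(C)=O
Why: Standard acylation gives the meso diacetate needed for enzymatic desymmetrisation.

Step 9
Reactants: 13 cis-cyclopent-4-ene-1,3-diyl diacetate
Product: 14 (1R,4S)-4-hydroxycyclopent-2-en-1-yl acetate
Conditions: electric eel acetylcholinesterase, phosphate buffer (pH 6.9), rt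
Reagents that add atoms: none
Why: Enzymatic desymmetrisation hydrolyses one enantiotopic acetate of the meso diester and sets both stereocentres in high ee.

Step 10
Reactants: 14 (1R,4S)-4-hydroxycyclopent-2-en-1-yl acetate
Product: 15 (1R,4S)-4-{[tert-butyl(dimethyl)silyl]oxy}cyclopent-2-en-1-yl acetate
Conditions: TBSCl, imidazole, DMF, rt
Reagents that add atoms: tert-butyldimethylsilyl chloride, CC(C)(C)[Si](C)(C)Cl
Why: Silylation of the free hydroxyl makes that carbon (the future C2) the one that stays stereogenic after the other oxygen is oxidised.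

Step 11
Reactants: 15 (1R,4S)-4-{[tert-butyl(dimethyl)silyl]oxy}cyclopent-2-en-1-yl acetate
Product: 16 (1R,4S)-4-{[tert-butyl(dimethyl)silyl]oxy}cyclopent-2-en-1-ol
Conditions: K2CO3 (cat.), MeOH, 0 °C
Reagents that add atoms: none
Why: Mild transesterification removes the acetate without touching the silyl ether or the stereocentres.

Step 12
Reactants: 16 (1R,4S)-4-{[tert-butyl(dimethyl)silyl]oxy}cyclopent-2-en-1-ol
Product: 17 (4S)-4-{[tert-butyl(dimethyl)silyl]oxy}cyclopent-2-en-1-one
Conditions: MnO2, CH2Cl2, rt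
Reagents that add atoms: none
Why: Allylic oxidation with MnO2 gives the (S)-enone, whose silyloxy carbon is the control element for the next bond formations.

Step 13
Reactants: 18 3,4-dimethoxybenzoic acid
Product: 19 3,4-dimethoxybenzoyl chloride
Conditions: (COCl)2, DMF (cat.), CH2Cl2, 0 °C to rt
Reagents that add atoms: oxalyl chloride, O=C(Cl)C(=O)Cl
Why: Vilsmeier-type activation converts the acid into the acyl chloride used to trap the aldolate.

Step 14
Reactants: 17 (4S)-4-{[tert-butyl(dimethyl)silyl]oxy}cyclopent-2-en-1-one; 9 2-[(2R,3R)-3-({[tert-butyl(dimethyl)silyl]oxy}methyl)-2-methyloxiran-2-yl]acetaldehyde; 19 3,4-dimethoxybenzoyl chloride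
Product: 22 (1R)-1-[(1R,2S,3S)-3-{[tert-butyl(dimethyl)silyl]oxy}-2-methyl-5-oxocyclopentyl]-2-[(2R,3R)-3-({[tert-butyl(dimethyl)silyl]oxy}methyl)-2-methyloxiran-2-yl]ethyl 3,4-dimethoxybenzoate, via magnesium enolate 20 (not isolated), via magnesium aldolate 21 (not isolated)
Conditions: MeMgBr (1.05 equiv), CuBr·SMe2 (5 mol %), THF, −78 °C; then 9, −78 °C; then 19, DMAP (cat.), −78 to −20 °C
Reagents that add atoms: methylmagnesium bromide, C[Mg]Br
Why: Copper-catalysed conjugate addition places methyl trans to the silyloxy group, the resulting cyclic (E) magnesium enolate adds to the aldehyde trans to that methyl through a chair Zimmerman–Traxler transition state to give the anti (6R) aldolate (three-component coupling), and O-acylation in the same flask installs the veratroate and blocks retro-aldol.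

Step 15
Reactants: 22 the keto ester from step 14
Product: 23 (1R)-1-[(1R,2S,3S,5S)-3-{[tert-butyl(dimethyl)silyl]oxy}-5-hydroxy-2-methyl-5-(propan-2-yl)cyclopentyl]-2-[(2R,3R)-3-({[tert-butyl(dimethyl)silyl]oxy}methyl)-2-methyloxiran-2-yl]ethyl 3,4-dimethoxybenzoate
Conditions: iPrMgCl, CeCl3 (anhydrous), THF, −78 °C
Reagents that add atoms: isopropylmagnesium chloride, CC(C)[Mg]Cl
Why: Organocerium (Imamoto) 1,2-addition is weakly basic and ketone-selective, and attack from the face opposite the C5 side chain and the C2 silyloxy group puts isopropyl cis to H5 and the tertiary hydroxyl cis to C6 (4S).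

Step 16
Reactants: 23 the tertiary alcohol from step 15
Product: 24 (1R)-1-[(1R,2S,3S,5S)-3,5-dihydroxy-2-methyl-5-(propan-2-yl)cyclopentyl]-2-[(2R,3R)-3-(hydroxymethyl)-2-methyloxiran-2-yl]ethyl 3,4-dimethoxybenzoate
Conditions: HF·pyridine, pyridine, THF, 0 °C to rt
Reagents that add atoms: none
Why: Pyridine-buffered fluoride desilylation removes both TBS ethers without opening the trisubstituted oxirane or moving the aryl ester.

Step 17
Reactants: 24 the triol from step 16
Product: 25 (1R)-1-[(1R,2S,5S)-5-hydroxy-2-methyl-3-oxo-5-(propan-2-yl)cyclopentyl]-2-[(2R,3S)-3-formyl-2-methyloxiran-2-yl]ethyl 3,4-dimethoxybenzoate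
Conditions: Dess–Martin periodinane (3 equiv), pyridine, CH2Cl2, 0 °C to rt
Reagents that add atoms: none
Why: Dess–Martin oxidation converts the secondary C2 alcohol into the ketone and the primary epoxy alcohol into the non-enolisable α,β-epoxy aldehyde in one operation, the tertiary alcohol being inert.

Step 18
Reactants: 25 the keto aldehyde from step 17
Product: 28 ring-closed ketone (target skeleton with a C2 ketone and a C10 triethylsilyl ether, all other centres as in the target), via dilithium enolate alkoxide 26 (not isolated), via dilithium aldolate 27 (not isolated)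
Conditions: LiN(SiMe3)2 (2.2 equiv), THF (0.002 M, slow addition of 25), −78 °C; then Et3SiCl (1.1 equiv), −78 °C; AcOH quench
Reagents that add atoms: chlorotriethylsilane, CC[Si](Cl)(CC)CC
Why: Intramolecular aldol addition of an aldolate-type dianion, in which the C4 lithium alkoxide steers enolisation to C1, the enolate adds through a lithium-chelated closed transition state on the face away from C6 (trans ring fusion, methyl cis to C6) to the Felkin–Anh/Cornforth face of the epoxy aldehyde (anti to the C9–O bond, 10R), and in situ silylation of the secondary aldolate stops retro-aldol and Payne rearrangement.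

Step 19
Reactants: 28 the ring-closed ketone from step 18
Product: 29 C2 alcohol (target skeleton with free C2 hydroxyl cis to the C1 methyl and a C10 triethylsilyl ether)
Conditions: Et2BOMe, NaBH4, THF/MeOH (4:1), −78 °C; MeOH co-evaporation
Reagents that add atoms: none
Why: Narasaka–Prasad reduction ties the tertiary C4 hydroxyl and the C2 ketone into a diethylboron chelate on one face so that external hydride adds from the other, giving the cis-1,3-diol (2S).

Step 20
Reactants: 29 the C2 alcohol from step 19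
Product: 30 10-O-triethylsilyl ether of the target
Conditions: Ac2O, DMAP (cat.), pyridine, CH2Cl2, 0 °C to rt
Reagents that add atoms: acetic anhydride, CC(=O)OC(C)=O
Why: DMAP-catalysed acetylation reacts only at the single free secondary hydroxyl (C2), the tertiary C4 hydroxyl being too hindered and C10 being silylated.

Step 21
Reactants: 30 10-O-triethylsilyl ether of the target
Product: 31 (1R,2S,4S,5R,6R,8R,9R,10R)-2-acetoxy-8,9-epoxy-4,10-dihydroxydaucan-6-yl 3,4-dimethoxybenzoate (target)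
Conditions: HF·pyridine, pyridine, THF, 0 °C
Reagents that add atoms: none
Why: Buffered fluoride desilylation frees the C10 hydroxyl without acyl migration or oxirane opening.

## Compound list

1 | but-3-yn-1-ol | C#CCCO | starting material
2 | 1-[(but-3-yn-1-yloxy)methyl]-4-methoxybenzene | COc1ccc(COCCC#C)cc1 | intermediate
3 | (E)-{4-[(4-methoxybenzyl)oxy]-2-methylbut-1-en-1-yl}dimethylalane | COc1ccc(COCC/C(C)=C/[Al](C)C)cc1 | intermediate
4 | lithium butyl{(E)-4-[(4-methoxybenzyl)oxy]-2-methylbut-1-en-1-yl}dimethylalanate | [Li+].COc1ccc(COCC/C(C)=C/[Al-](C)(C)CCCC)cc1 | intermediate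
5 | (E)-5-[(4-methoxybenzyl)oxy]-3-methylpent-2-en-1-ol | COc1ccc(COCC/C(C)=C/CO)cc1 | intermediate
6 | [(2R,3R)-3-{2-[(4-methoxybenzyl)oxy]ethyl}-3-methyloxiran-2-yl]methanol | COc1ccc(COCC[C@@]2(C)O[C@@H]2CO)cc1 | intermediate
7 | tert-butyl{[(2R,3R)-3-{2-[(4-methoxybenzyl)oxy]ethyl}-3-methyloxiran-2-yl]methoxy}dimethylsilane | COc1ccc(COCC[C@@]2(C)O[C@@H]2CO[Si](C)(C)C(C)(C)C)cc1 | intermediate
8 | 2-[(2R,3R)-3-({[tert-butyl(dimethyl)silyl]oxy}methyl)-2-methyloxiran-2-yl]ethan-1-ol | OCC[C@@]1(C)O[C@@H]1CO[Si](C)(C)C(C)(C)C | intermediate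
9 | 2-[(2R,3R)-3-({[tert-butyl(dimethyl)silyl]oxy}methyl)-2-methyloxiran-2-yl]acetaldehyde | O=CC[C@@]1(C)O[C@@H]1CO[Si](C)(C)C(C)(C)C | intermediate
10 | cyclopenta-1,3-diene | C1=CC=CC1 | starting material
11 | 2,3-dioxabicyclo[2.2.1]hept-5-ene (meso endoperoxide) | O1[C@H]2C=C[C@@H](O1)C2 | intermediate
12 | cis-cyclopent-2-ene-1,4-diol (meso) | O[C@H]1C=C[C@@H](O)C1 | intermediate
13 | cis-cyclopent-4-ene-1,3-diyl diacetate (meso) | CC(=O)O[C@H]1C=C[C@@H](OC(C)=O)C1 | intermediate
14 | (1R,4S)-4-hydroxycyclopent-2-en-1-yl acetate | CC(=O)O[C@H]1C=C[C@@H](O)C1 | intermediate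
15 | (1R,4S)-4-{[tert-butyl(dimethyl)silyl]oxy}cyclopent-2-en-1-yl acetate | CC(=O)O[C@H]1C=C[C@@H](O[Si](C)(C)C(C)(C)C)C1 | intermediate
16 | (1R,4S)-4-{[tert-butyl(dimethyl)silyl]oxy}cyclopent-2-en-1-ol | O[C@H]1C=C[C@@H](O[Si](C)(C)C(C)(C)C)C1 | intermediate
17 | (4S)-4-{[tert-butyl(dimethyl)silyl]oxy}cyclopent-2-en-1-one | O=C1C=C[C@@H](O[Si](C)(C)C(C)(C)C)C1 | intermediate
18 | 3,4-dimethoxybenzoic acid | COc1ccc(C(=O)O)cc1OC | starting material
19 | 3,4-dimethoxybenzoyl chloride | COc1ccc(C(Cl)=O)cc1OC | intermediate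
20 | bromomagnesium (3S,4S)-4-{[tert-butyl(dimethyl)silyl]oxy}-3-methylcyclopent-1-en-1-olate (methyl trans to silyloxy) | Br[Mg]OC1=C[C@H](C)[C@@H](O[Si](C)(C)C(C)(C)C)C1 | intermediate
21 | bromomagnesium (1R)-1-[(1R,2S,3S)-3-{[tert-butyl(dimethyl)silyl]oxy}-2-methyl-5-oxocyclopentyl]-2-[(2R,3R)-3-({[tert-butyl(dimethyl)silyl]oxy}methyl)-2-methyloxiran-2-yl]ethan-1-olate | Br[Mg]O[C@H](C[C@@]1(C)O[C@@H]1CO[Si](C)(C)C(C)(C)C)[C@H]1[C@H](C)[C@@H](O[Si](C)(C)C(C)(C)C)CC1=O | intermediate
22 | (1R)-1-[(1R,2S,3S)-3-{[tert-butyl(dimethyl)silyl]oxy}-2-methyl-5-oxocyclopentyl]-2-[(2R,3R)-3-({[tert-butyl(dimethyl)silyl]oxy}methyl)-2-methyloxiran-2-yl]ethyl 3,4-dimethoxybenzoate | COc1ccc(C(=O)O[C@H](C[C@@]2(C)O[C@@H]2CO[Si](C)(C)C(C)(C)C)[C@H]2[C@H](C)[C@@H](O[Si](C)(C)C(C)(C)C)CC2=O)cc1OC | intermediate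
23 | (1R)-1-[(1R,2S,3S,5S)-3-{[tert-butyl(dimethyl)silyl]oxy}-5-hydroxy-2-methyl-5-(propan-2-yl)cyclopentyl]-2-[(2R,3R)-3-({[tert-butyl(dimethyl)silyl]oxy}methyl)-2-methyloxiran-2-yl]ethyl 3,4-dimethoxybenzoate | COc1ccc(C(=O)O[C@H](C[C@@]2(C)O[C@@H]2CO[Si](C)(C)C(C)(C)C)[C@H]2[C@H](C)[C@@H](O[Si](C)(C)C(C)(C)C)C[C@]2(O)C(C)C)cc1OC | intermediate
24 | (1R)-1-[(1R,2S,3S,5S)-3,5-dihydroxy-2-methyl-5-(propan-2-yl)cyclopentyl]-2-[(2R,3R)-3-(hydroxymethyl)-2-methyloxiran-2-yl]ethyl 3,4-dimethoxybenzoate | COc1ccc(C(=O)O[C@H](C[C@@]2(C)O[C@@H]2CO)[C@H]2[C@H](C)[C@@H](O)C[C@]2(O)C(C)C)cc1OC | intermediate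
25 | (1R)-1-[(1R,2S,5S)-5-hydroxy-2-methyl-3-oxo-5-(propan-2-yl)cyclopentyl]-2-[(2R,3S)-3-formyl-2-methyloxiran-2-yl]ethyl 3,4-dimethoxybenzoate | COc1ccc(C(=O)O[C@H](C[C@@]2(C)O[C@@H]2C=O)[C@H]2[C@H](C)C(=O)C[C@]2(O)C(C)C)cc1OC | intermediate
26 | dilithium enolate alkoxide of 25 (C1=C2 enolate, C4 alkoxide) | [Li+].[Li+].COc1ccc(C(=O)O[C@H](C[C@@]2(C)O[C@@H]2C=O)[C@H]2C(C)=C([O-])C[C@]2([O-])C(C)C)cc1OC | intermediate
27 | dilithium aldolate (ring-closed C2 ketone, C10 and C4 alkoxides) | [Li+].[Li+].COc1ccc(C(=O)O[C@@H]2C[C@@]3(C)O[C@@H]3[C@H]([O-])[C@]3(C)C(=O)C[C@]([O-])(C(C)C)[C@@H]23)cc1OC | intermediate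
28 | ring-closed ketone: target skeleton with C2 ketone and C10 triethylsilyl ether | COc1ccc(C(=O)O[C@@H]2C[C@@]3(C)O[C@@H]3[C@H](O[Si](CC)(CC)CC)[C@]3(C)C(=O)C[C@](O)(C(C)C)[C@@H]23)cc1OC | intermediate
29 | C2 alcohol: target skeleton with free C2 hydroxyl (cis to C1 methyl) and C10 triethylsilyl ether | COc1ccc(C(=O)O[C@@H]2C[C@@]3(C)O[C@@H]3[C@H](O[Si](CC)(CC)CC)[C@]3(C)[C@@H](O)C[C@](O)(C(C)C)[C@@H]23)cc1OC | intermediate
30 | 10-O-triethylsilyl ether of the target | COc1ccc(C(=O)O[C@@H]2C[C@@]3(C)O[C@@H]3[C@H](O[Si](CC)(CC)CC)[C@]3(C)[C@@H](OC(C)=O)C[C@](O)(C(C)C)[C@@H]23)cc1OC | intermediate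
31 | (1R,2S,4S,5R,6R,8R,9R,10R)-2-acetoxy-8,9-epoxy-4,10-dihydroxydaucan-6-yl 3,4-dimethoxybenzoate | COc1ccc(C(=O)O[C@@H]2C[C@@]3(C)O[C@@H]3[C@H](O)[C@]3(C)[C@@H](OC(C)=O)C[C@](O)(C(C)C)[C@@H]23)cc1OC | target

## Step count and risks

Total step count: 21. Longest linear sequence: 14 (steps 1–6 or steps 7–12, then steps 14–21).

Steps most likely to fail:

Step 18. The ring closure creates a seven-membered ring with a trans-fused oxirane and a quaternary centre, and it relies on alkoxide-directed enolisation at C1, so strain, regiochemistry or retro-aldol may defeat it. The fallback sets out from 25 and comes back at 28. Compound 25 is brominated at C1 with pyridinium tribromide in pyridine-buffered THF to give the tertiary α-bromo ketone F1. SmI2 in THF at −78 °C then generates the samarium enolate at C1 only, without base, and this closes onto the aldehyde in a Reformatsky-type aldol to give the ring-closed aldol with a free C10 hydroxyl F2. Silylation of the secondary alcohol with Et3SiCl and imidazole gives 28.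

Step 14. The β,γ-epoxy aldehyde 9 may isomerise to a γ-hydroxy enal under the enolate conditions, or the aldol may be poorly selective. The fallback sets out from 5 and comes back at 24, and moves the epoxidation to after the coupling. Compound 5 is silylated (TBSCl, imidazole) to the allylic silyl ether F3, the PMB group is removed with DDQ to give the homoallylic alcohol F4, and Dess–Martin oxidation gives the β,γ-unsaturated aldehyde F5. The same three-component coupling with 17, MeMgBr and 19 gives the olefinic keto ester F6. Organocerium addition (iPrMgCl, CeCl3) gives the olefinic tertiary alcohol F7, and HF·pyridine gives the allylic alcohol triol F8. Sharpless epoxidation of the primary allylic alcohol (Ti(OiPr)4, D-(−)-diethyl tartrate, t-BuOOH) gives 24.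

Step 15. The β-aroyloxy ketone 22 may eliminate the C6 ester or lose it to the organometallic. The fallback sets out from 17 and 9 and comes back at 23. The coupling is run without the acid chloride and quenched cold to isolate the free anti aldol F9. Excess iPrMgCl and CeCl3 add to the chelated β-hydroxy ketone to give the diol F10. Acylation of the secondary hydroxyl only, with 19, Et3N and DMAP at 0 °C, gives 23.

## Further compounds

F1 | step 18 | C1 α-bromo ketone of 25 (bromine anti to the side chain) | COc1ccc(C(=O)O[C@H](C[C@@]2(C)O[C@@H]2C=O)[C@H]2[C@](C)(Br)C(=O)C[C@]2(O)C(C)C)cc1OC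
F2 | step 18 | ring-closed aldol with free C10 hydroxyl (28 without the silyl group) | COc1ccc(C(=O)O[C@@H]2C[C@@]3(C)O[C@@H]3[C@H](O)[C@]3(C)C(=O)C[C@](O)(C(C)C)[C@@H]23)cc1OC
F3 | step 14 | tert-butyl{[(E)-5-[(4-methoxybenzyl)oxy]-3-methylpent-2-en-1-yl]oxy}dimethylsilane | COc1ccc(COCC/C(C)=C/CO[Si](C)(C)C(C)(C)C)cc1
F4 | step 14 | (E)-5-{[tert-butyl(dimethyl)silyl]oxy}-3-methylpent-3-en-1-ol | OCC/C(C)=C/CO[Si](C)(C)C(C)(C)C
F5 | step 14 | (E)-5-{[tert-butyl(dimethyl)silyl]oxy}-3-methylpent-3-enal | O=CC/C(C)=C/CO[Si](C)(C)C(C)(C)C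
F6 | step 14 | olefinic analogue of 22 (E alkene in place of the oxirane) | COc1ccc(C(=O)O[C@H](C/C(C)=C/CO[Si](C)(C)C(C)(C)C)[C@H]2[C@H](C)[C@@H](O[Si](C)(C)C(C)(C)C)CC2=O)cc1OC
F7 | step 14 | olefinic analogue of 23 | COc1ccc(C(=O)O[C@H](C/C(C)=C/CO[Si](C)(C)C(C)(C)C)[C@H]2[C@H](C)[C@@H](O[Si](C)(C)C(C)(C)C)C[C@]2(O)C(C)C)cc1OC
F8 | step 14 | olefinic analogue of 24 (primary allylic alcohol) | COc1ccc(C(=O)O[C@H](C/C(C)=C/CO)[C@H]2[C@H](C)[C@@H](O)C[C@]2(O)C(C)C)cc1OC
F9 | step 15 | free anti aldol (22 without the aroyl group) | O[C@H](C[C@@]1(C)O[C@@H]1CO[Si](C)(C)C(C)(C)C)[C@H]1[C@H](C)[C@@H](O[Si](C)(C)C(C)(C)C)CC1=O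
F10 | step 15 | diol (23 without the aroyl group) | O[C@H](C[C@@]1(C)O[C@@H]1CO[Si](C)(C)C(C)(C)C)[C@H]1[C@H](C)[C@@H](O[Si](C)(C)C(C)(C)C)C[C@]1(O)C(C)C
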